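**Remark on the chemistry.** Labdane numbering is used throughout: C1–C10 decalin (ring A = C1–C5, C10; ring B = C5–C10), C11–C16 side chain and lactone, C17 exocyclic methylene carbon, C18 (methyl) and C19 (CH2OH) on C4, C20 methyl on C10. α is the decalin face that carries C20, β the opposite face. β-Keto ester 9 is drawn as one keto form; it equilibrates with its enol and its C4 configuration is set only in step 4.

**Plan**
1. Retrosynthetic cuts: C12–C13 (acylation of a hydroxy-lactone enolate, then ketone reduction), C8=C17 (Wittig), C9–C11 (enol triflate coupling), C4–C18 (enolate methylation), and ring A at C1–C10 plus C3–C4, which leads back to methyl acrylate and a ring B keto ester made from (S)-carvone and tert-butyl acetate.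
2. Enabling feature: C10 and C4 flank C5–H and each is α to a carbonyl (C9 ketone, C19 tert-butyl ester), so ring B carries a latent 1,3-bis-nucleophile that matches the C1/C3 bis-electrophile of an acrylate; ring A closes by a Michael–Dieckmann [3+3] annulation.
3. Forward order: ring B from carvone → C5 arm → ring A (annulation) → C4 methyl → excision of the carvone isopropenyl at C7 → 3,19-diol as acetonide → C9 side chain and C8 methylene → lactone.
4. Stereochemistry of the decalin: carvone C5 (S) is the only chiral source; C5 by addition anti to isopropenyl, C10 anti to the C5 arm, C4 by methylation opposite C20, C3 by axial hydride, C9–H by hydroboration opposite C20 (thermodynamically backed at the C8 ketone).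
5. Stereochemistry of the side chain: C14 from (S)-3-hydroxy-γ-butyrolactone, C13 trans to the C14 oxygen, C12 by chelation-controlled reduction.

Key step: step 3

**Step 1**
Reactants: 1 tert-butyl acetate
Product: 3 1-tert-butoxy-1-(trimethylsilyloxy)ethene, via lithium enolate 2 (not isolated)
Conditions: LiN(iPr)2, THF, −78 °C; Me3SiCl, DMPU, −78 °C → rt; distillation
Reagents that add atoms: chlorotrimethylsilane, C[Si](C)(C)Cl
Why: O-silylation of the ester enolate in the presence of DMPU is the standard route to ketene silyl acetals.

**Step 2**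
Reactants: 4 (S)-(+)-carvone; 3 ketene silyl acetal
Product: 5 tert-butyl 2-[(1R,5S)-2-methyl-5-(prop-1-en-2-yl)-3-(trimethylsilyloxy)cyclohex-2-en-1-yl]acetate
Conditions: Tf2NH (1 mol %), CH2Cl2, −78 °C; Et3N quench
Reagents that add atoms: none
Why: Mukaiyama–Michael addition with silyl transfer to the enolate oxygen should give the regiodefined C9–C10 silyl enol ether, and the nucleophile should add to C5 anti to the isopropenyl group (axial attack on the carvone half-chair), which sets C5.

**Step 3**
Reactants: 5 silyl enol ether; 6 methyl acrylate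
Product: 9 trans-decalin β-keto ester (3,9-dioxo; CO2tBu on C4; 7β-isopropenyl; 10α-methyl; 5β-H), via potassium enolate 7 (not isolated), via Michael adduct 8 (not isolated)
Conditions: KOtBu (1.2 equiv), THF, −30 °C; methyl acrylate (1.1 equiv, slow addition), −78 °C → rt; AcOH
Reagents that add atoms: none
Why: KOtBu cleaves the Si–O bond to give the regiodefined tetrasubstituted potassium enolate 7, which adds through C10 to methyl acrylate (C1–C10); proton transfer then moves the charge from C2 to the tert-butyl ester α-carbon C4, whose enolate acylates the methyl ester carbon C3 (C3–C4) with loss of methoxide, and deprotonation of the new β-keto ester makes the sequence irreversible. The closest known reaction type is the tandem Michael–Dieckmann (Michael–Claisen) annulation of a keto ester with an acrylate. Ring A closes in the 6-exo-trig mode at the ester carbonyl with the enolate exocyclic (6-enolexo). C10 is set by substrate control: A(1,2) strain with the C10 methyl holds the C5 arm pseudoaxial, so the acrylate should add to the opposite enolate face and C1 ends trans to the C4 arm, which also fixes the trans ring fusion; C4 stays enolisable and is set in step 4. Three selectivities are needed: the C10 (not C8) enolate, secured by the silyl enol ether; attack of C4 on C3 rather than of C2 on C19, secured because the tert-butyl ester can act only as the nucleophile; and single addition of acrylate, secured by slow addition at low temperature. The bridged product from Claisen attack of C8 on C3 cannot form a stabilised enolate and should revert.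

**Step 4**
Reactants: 9 β-keto ester
Product: 10 4β-methyl-4α-(tert-butoxycarbonyl) diketone (3,9-dioxo; 7β-isopropenyl)
Conditions: K2CO3, MeI, acetone, 50 °C
Reagents that add atoms: iodomethane, CI
Why: C-alkylation of the β-keto ester enolate; MeI should approach C4 from the β face, opposite the axial C10 methyl, so the new methyl (C18) becomes equatorial and the ester (C19) axial.

**Step 5**
Reactants: 10 methylated diketo ester
Product: 12 diketo ester without the C7 substituent, via methoxy hydroperoxide 11 (not isolated)
Conditions: O3, MeOH, −78 °C; then FeSO4·7H2O (1.2 equiv), PhSH (1.5 equiv), −78 °C → rt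
Reagents that add atoms: none
Why: Hydrodealkenylation: ozonolysis in methanol gives the α-methoxy hydroperoxide, divalent iron reduces it to an alkoxy radical that loses methyl acetate by β-scission, and the C7 radical takes a hydrogen atom from the thiol; no stereocenter is touched.

**Step 6**
Reactants: 12 diketo ester
Product: 13 3α,9α,19-triol
Conditions: LiAlH4, THF, 0 °C → reflux
Reagents that add atoms: none
Why: Hydride reduces both ketones and the tert-butyl ester; at C3 axial delivery from the β face (away from the axial C19 and C20 groups) should give the equatorial 3α-alcohol, and the C9 configuration is of no consequence.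

**Step 7**
Reactants: 13 triol
Product: 14 3α,19-O-isopropylidene-9α-ol
Conditions: Me2C(OMe)2, PPTS (cat.), acetone, rt
Reagents that add atoms: 2,2-dimethoxypropane, COC(C)(C)OC
Why: Acetalisation; the cis 3α,19-diol closes to the six-membered acetonide and the isolated C9 hydroxyl stays free.

**Step 8**
Reactants: 14 acetonide alcohol
Product: 15 9-ketone acetonide
Conditions: Dess–Martin periodinane, pyridine, CH2Cl2, 0 °C → rt
Reagents that add atoms: none
Why: Dess–Martin oxidation of the only free secondary alcohol under buffered conditions that spare the acetonide.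

**Step 9**
Reactants: 15 ketone
Product: 17 C8=C9 enol triflate, via potassium enolate 16 (not isolated)
Conditions: KN(SiMe3)2, THF, −78 °C; PhNTf2, −78 → 0 °C; aq. NH4Cl
Reagents that add atoms: N-phenylbis(trifluoromethanesulfonimide), O=S(=O)(N(c1ccccc1)S(=O)(=O)C(F)(F)F)C(F)(F)F
Why: The ketone can enolise only toward C8 (C10 is quaternary), so O-triflation of the enolate should give a single enol triflate.

**Step 10**
Reactants: 17 enol triflate
Product: 18 methyl ester with C9–CH2CO2Me and the C8=C9 double bond
Conditions: BrZnCH2CO2Me (from methyl bromoacetate and Zn dust, THF), Pd(PPh3)4 (5 mol %), THF/DMPU, 60 °C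
Reagents that add atoms: methyl bromoacetate (used as its zinc enolate), COC(=O)CBr
Why: Negishi-type cross-coupling of the Reformatsky reagent with the alkenyl triflate on zerovalent palladium joins C9 to C11 and keeps the double bond at C8–C9.

**Step 11**
Reactants: 18 unsaturated ester
Product: 20 8β-hydroxy-9βH ester, via alkylborane 19 (not isolated)
Conditions: BH3·THF, THF, 0 °C → rt; then 30% H2O2, aq. NaOAc, 0 °C → rt
Reagents that add atoms: hydrogen peroxide, OO
Why: Hydroboration–oxidation; boron goes to the less substituted C8 and hydrogen to C9 by syn addition on the β face, opposite the axial C10 methyl, so C9–H should be β and the side chain equatorial, and oxidation proceeds with retention.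

**Step 12**
Reactants: 20 hydroxy ester
Product: 21 8-oxo ester
Conditions: Dess–Martin periodinane, pyridine, CH2Cl2, 0 °C → rt
Reagents that add atoms: none
Why: Dess–Martin oxidation gives the C8 ketone; C9 is now epimerisable and the equatorial side chain (9βH) is the thermodynamic isomer, which also corrects any facial leakage in step 11.

**Step 13**
Reactants: 21 keto ester
Product: 22 methyl ester with exocyclic C8=C17 methylene (C9–CH2CO2Me; 3α,19-acetonide)
Conditions: Ph3PCH3Br, KN(SiMe3)2, THF, 0 °C; then 21, 0 °C → rt
Reagents that add atoms: methyltriphenylphosphonium bromide, C[P+](c1ccccc1)(c1ccccc1)c1ccccc1.[Br-]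
Why: Wittig methylenation of the ketone (the ester is untouched) installs the exocyclic alkene, after which C9 can no longer epimerise.

**Step 14**
Reactants: 22 methyl ester; 23 (S)-3-hydroxy-γ-butyrolactone
Product: 25 12-oxo lactone (acetonide), via dilithium dianion 24 (not isolated)
Conditions: 23 (3 equiv), LiN(iPr)2 (6 equiv), THF, −78 → −40 °C; then 22, −78 → −20 °C; AcOH
Reagents that add atoms: none
Why: Crossed Claisen acylation of the preformed lactone alkoxide–enolate by the methyl ester forms C12–C13; the acyl group should enter anti to the C14 alkoxide, and the trans arrangement is also the thermodynamic one at the now acidic C13.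

**Step 15**
Reactants: 25 keto lactone
Product: 26 3,19-O-isopropylidene derivative of the target
Conditions: Zn(BH4)2, Et2O/THF, −30 → 0 °C
Reagents that add atoms: none
Why: Chelation-controlled reduction: zinc bridges the ketone and lactone carbonyl oxygens (the C14 hydroxyl can also bind), hydride should add to the chelate face opposite the C14 ring carbon, and this gives the 12,13-syn (12S) alcohol, which is also 1,3-syn to the C14 hydroxyl.

**Step 16**
Reactants: 26 acetonide
Product: 27 target, (3R,4R,5S,9R,10S,12S,13S,14S)-3,12,14,19-tetrahydroxylabd-8(17)-en-16,15-olide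
Conditions: AcOH/H2O (7:3), rt
Reagents that add atoms: none
Why: Mild acid hydrolysis of the acetonide should leave the β-hydroxy lactone and the exocyclic alkene untouched.

**Compound list**
1 | tert-butyl acetate | CC(=O)OC(C)(C)C | starting material
2 | lithium enolate of tert-butyl acetate | [Li+].[O-]C(=C)OC(C)(C)C | intermediate
3 | 1-tert-butoxy-1-(trimethylsilyloxy)ethene | C=C(O[Si](C)(C)C)OC(C)(C)C | intermediate
4 | (S)-(+)-carvone, (5S)-2-methyl-5-(prop-1-en-2-yl)cyclohex-2-en-1-one | CC1=CC[C@@H](CC1=O)C(C)=C | starting material
5 | tert-butyl 2-[(1R,5S)-2-methyl-5-(prop-1-en-2-yl)-3-(trimethylsilyloxy)cyclohex-2-en-1-yl]acetate (acetate arm trans to isopropenyl) | CC1=C(O[Si](C)(C)C)C[C@@H](C(C)=C)C[C@@H]1CC(=O)OC(C)(C)C | intermediate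
6 | methyl acrylate | C=CC(=O)OC | starting material
7 | potassium enolate of the ketone corresponding to 5 (C9–O−, C9=C10) | [K+].CC1=C([O-])C[C@@H](C(C)=C)C[C@@H]1CC(=O)OC(C)(C)C | intermediate
8 | Michael adduct, tert-butyl 2-[2-(3-methoxy-3-oxopropyl)-2-methyl-3-oxo-5-(prop-1-en-2-yl)cyclohexyl]acetate, propanoate chain trans to the acetate arm (present as its potassium ester enolate, drawn neutral) | COC(=O)CC[C@@]1(C)C(=O)C[C@@H](C(C)=C)C[C@@H]1CC(=O)OC(C)(C)C | intermediate
9 | trans-decalin β-keto ester: C3 and C9 ketones, CO2tBu on C4 (drawn 4β, equatorial; labile, keto–enol), 7β-isopropenyl, 10α-methyl, 5β-H | O=C1C[C@@H](C(C)=C)C[C@@H]2[C@@H](C(=O)OC(C)(C)C)C(=O)CC[C@@]12C | intermediate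
10 | as 9 with 4β-methyl and 4α-CO2tBu | O=C1C[C@@H](C(C)=C)C[C@@H]2[C@](C)(C(=O)OC(C)(C)C)C(=O)CC[C@@]12C | intermediate
11 | α-methoxy hydroperoxide from 10 (C7 bears C(CH3)(OCH3)OOH; epimers at that carbon) | O=C1C[C@@H](C(C)(OC)OO)C[C@@H]2[C@](C)(C(=O)OC(C)(C)C)C(=O)CC[C@@]12C | intermediate
12 | diketo ester: 3,9-dioxo, 4β-methyl, 4α-CO2tBu, 10α-methyl, 5β-H, C7 unsubstituted | O=C1CCC[C@@H]2[C@](C)(C(=O)OC(C)(C)C)C(=O)CC[C@@]12C | intermediate
13 | triol: 3α-OH, 9α-OH, 4α-CH2OH, 4β-methyl, 10α-methyl, 5β-H | O[C@@H]1CCC[C@@H]2[C@](C)(CO)[C@H](O)CC[C@@]12C | intermediate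
14 | 3α,19-O-isopropylidene acetal of 13 with free 9α-OH | O[C@@H]1CCC[C@@H]2[C@]3(C)COC(C)(C)O[C@@H]3CC[C@@]12C | intermediate
15 | 9-ketone with 3α,19-acetonide | O=C1CCC[C@@H]2[C@]3(C)COC(C)(C)O[C@@H]3CC[C@@]12C | intermediate
16 | potassium enolate of 15 (C9–O−, C8=C9) | [K+].[O-]C1=CCC[C@@H]2[C@]3(C)COC(C)(C)O[C@@H]3CC[C@@]12C | intermediate
17 | enol triflate at C9 with C8=C9 double bond, 3α,19-acetonide | O=S(=O)(OC1=CCC[C@@H]2[C@]3(C)COC(C)(C)O[C@@H]3CC[C@@]12C)C(F)(F)F | intermediate
18 | methyl ester: C9–CH2CO2Me, C8=C9 double bond, 3α,19-acetonide | COC(=O)CC1=CCC[C@@H]2[C@]3(C)COC(C)(C)O[C@@H]3CC[C@@]12C | intermediate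
19 | alkylborane: 8β-BH2, 9β-H | B[C@H]1CC[C@@H]2[C@]3(C)COC(C)(C)O[C@@H]3CC[C@@]2(C)[C@@H]1CC(=O)OC | intermediate
20 | hydroxy ester: 8β-OH, 9β-H, C9–CH2CO2Me | O[C@H]1CC[C@@H]2[C@]3(C)COC(C)(C)O[C@@H]3CC[C@@]2(C)[C@@H]1CC(=O)OC | intermediate
21 | keto ester: 8-oxo, 9β-H, C9–CH2CO2Me | O=C1CC[C@@H]2[C@]3(C)COC(C)(C)O[C@@H]3CC[C@@]2(C)[C@@H]1CC(=O)OC | intermediate
22 | methyl ester with exocyclic C8=C17, 9β-H, C9–CH2CO2Me, 3α,19-acetonide | C=C1CC[C@@H]2[C@]3(C)COC(C)(C)O[C@@H]3CC[C@@]2(C)[C@@H]1CC(=O)OC | intermediate
23 | (S)-3-hydroxy-γ-butyrolactone, (4S)-4-hydroxyoxolan-2-one | O=C1C[C@H](O)CO1 | starting material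
24 | dilithium alkoxide–enolate of 23 | [Li+].[Li+].[O-]C1=C[C@H]([O-])CO1 | intermediate
25 | 12-oxo lactone: C12 ketone, C13–H cis to 14-OH (C13 labile), 3α,19-acetonide | C=C1CC[C@@H]2[C@]3(C)COC(C)(C)O[C@@H]3CC[C@@]2(C)[C@@H]1CC(=O)[C@@H]1C(=O)OC[C@H]1O | intermediate
26 | 3α,19-O-isopropylidene derivative of the target (12S,13S,14S) | C=C1CC[C@@H]2[C@]3(C)COC(C)(C)O[C@@H]3CC[C@@]2(C)[C@@H]1C[C@H](O)[C@@H]1C(=O)OC[C@H]1O | intermediate
27 | target, (3R,4R,5S,9R,10S,12S,13S,14S)-3,12,14,19-tetrahydroxylabd-8(17)-en-16,15-olide | C=C1CC[C@@H]2[C@](C)(CO)[C@H](O)CC[C@@]2(C)[C@@H]1C[C@H](O)[C@@H]1C(=O)OC[C@H]1O | target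

**Totals and risks**
Total step count: 16. Longest linear sequence: 16 steps (1 → 27; 15 from carvone).

Most likely to fail:

- **Step 3.** Anionic oligomerisation of the acrylate may compete with the Michael addition. The sequence may also stall after the first bond, because ring closure has to pass through the ring B conformer with an axial isopropenyl group, and a slow Dieckmann step leaves time for retro-Claisen pathways. Fallback: setting out from 5, the potassium enolate (KOtBu, THF, −78 °C) would be added to acrylonitrile, and the keto nitrile F1 would be isolated. KOtBu in THF/tBuOH would then close ring A by Thorpe–Ziegler addition of the tert-butyl ester enolate (C4) to the nitrile carbon (C3), giving the enamino ester F2. Dilute aqueous HCl in THF would hydrolyse the enamine and return to the route at 9. The two bonds are then made in separate operations with an acceptor and an electrophile that do not revert.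

- **Step 14.** Proton exchange between the lactone enolate and the ester, slow acyl transfer, and self-condensation of the lactone enolate on warming may limit conversion. Fallback: setting out from 22, reduction with iBu2AlH (CH2Cl2, −78 °C) would give the aldehyde F4. Lactone 23 would be silylated (tBuMe2SiCl, imidazole, DMF) to the silyl ether F5. Its lithium enolate (LiN(iPr)2, THF, −78 °C) would add to F4 anti to the silyloxy group to give the aldol adduct F6, as a mixture at C12. Dess–Martin oxidation would converge both epimers on the keto lactone silyl ether F7, and HF·pyridine would remove the silyl group and return to the route at 25.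

- **Step 10.** Oxidative addition and transmetalation at the hindered triflate next to the quaternary C10 may be slow, and the double bond may drift into conjugation with the ester. Fallback: setting out from ketone 15, Peterson olefination with the lithium enolate of methyl (trimethylsilyl)acetate (LiN(iPr)2, THF, −78 °C → rt) would give the exocyclic unsaturated ester F3. Deprotonation at C8 to the dienolate (LiN(iPr)2, DMPU, THF, −78 °C) and kinetic α-protonation (AcOH, −78 °C) would move the double bond to C8–C9 and return to the route at 18.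

**Further compounds**
F1 | step 3 | keto nitrile, tert-butyl 2-[2-(2-cyanoethyl)-2-methyl-3-oxo-5-(prop-1-en-2-yl)cyclohexyl]acetate, cyanoethyl chain trans to the acetate arm | N#CCC[C@@]1(C)C(=O)C[C@@H](C(C)=C)C[C@@H]1CC(=O)OC(C)(C)C
F2 | step 3 | enamino ester, ring A closed with C3–NH2 and C3=C4 bearing CO2tBu | O=C1C[C@@H](C(C)=C)C[C@@H]2C(C(=O)OC(C)(C)C)=C(N)CC[C@@]12C
F3 | step 10 | exocyclic unsaturated ester, C9=C11H–CO2Me (E/Z mixture), 3α,19-acetonide | COC(=O)C=C1CCC[C@@H]2[C@]3(C)COC(C)(C)O[C@@H]3CC[C@@]12C
F4 | step 14 | aldehyde, C9–CH2CHO with exocyclic C8=C17 and 3α,19-acetonide | C=C1CC[C@@H]2[C@]3(C)COC(C)(C)O[C@@H]3CC[C@@]2(C)[C@@H]1CC=O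
F5 | step 14 | (S)-3-(tert-butyldimethylsilyloxy)-γ-butyrolactone | O=C1C[C@H](O[Si](C)(C)C(C)(C)C)CO1
F6 | step 14 | aldol adduct, 12-hydroxy (both C12 epimers), 14-O-silyl, 3α,19-acetonide | C=C1CC[C@@H]2[C@]3(C)COC(C)(C)O[C@@H]3CC[C@@]2(C)[C@@H]1CC(O)[C@@H]1C(=O)OC[C@H]1O[Si](C)(C)C(C)(C)C
F7 | step 14 | 12-oxo lactone 14-O-silyl ether, 3α,19-acetonide | C=C1CC[C@@H]2[C@]3(C)COC(C)(C)O[C@@H]3CC[C@@]2(C)[C@@H]1CC(=O)[C@@H]1C(=O)OC[C@H]1O[Si](C)(C)C(C)(C)C
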